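**Plan**
- Retrosynthesis: the benzyl ether on the ring B phenol is removed first. Ring C is then cut at C2–C3 and at O1–C8a in one stroke. This leaves an aldehyde (C2 and O1) and the four-carbon unit C3–C4–C4a–C8a of an acetylated ring A.
- Enabling feature: in ring A the C5 hydroxyl and the C8 methoxyl stand para to each other (a hydroquinone monomethyl ether). Ring A can therefore be raised to the p-quinone monoketal level [C5=O, C8(OMe)2]. C8a–H is then the β-carbon of both C4=O and C5=O, and C3=C4(OSiMe3)–C4a=C8a is a 2-silyloxydiene.
- Forward: 1,2,3,4-tetramethoxybenzene (ring A) is acetylated and mono-demethylated, dearomatised with PhI(OAc)2/MeOH and converted into the enol silane. The ring B aldehyde is benzylated separately.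
- Union: an asymmetric Mukaiyama aldol/oxa-Michael/aromatisation cascade (a formal hetero-Diels–Alder reaction) closes ring C. Ring A returns to the arene by loss of one ketal methoxyl, which leaves 8-OMe and 5-OH. Neutral hydrogenolysis ends the route.
- Stereochemistry: C2 is the only stereocentre. A chiral acyloxyborane sets it in the C2–C3 bond formation (Si face of the aldehyde). The C2–O bond is never broken afterwards, and all later operations are non-basic, so ring opening to the chalcone cannot scramble it.

Key step: step 5

Assumption: the facial preference established for benzaldehyde-type substrates with tartrate-derived acyloxyboranes is taken to hold for the 2,6-dialkoxybenzaldehyde 7; the catalyst ligand is a known compound prepared separately and is not counted as a step.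

Step 1
Reactants: 1 1,2,3,4-tetramethoxybenzene
Product: 3 1-(2-hydroxy-3,4,5-trimethoxyphenyl)ethan-1-one, via tetramethoxyacetophenone 2 (not isolated)
Conditions: AcCl (1.1 equiv), AlCl3 (2.2 equiv), CH2Cl2, 0 °C to rt; then cold dilute aqueous HCl
Reagents that add atoms: acetyl chloride CC(=O)Cl
Why: Friedel–Crafts acylation takes place at one of the two equivalent free positions of the electron-rich ring, and the excess AlCl3 then cleaves only the methyl ether ortho to the new ketone through a six-membered aluminium chelate, the usual selectivity of Lewis-acid demethylation of ortho-methoxyaryl ketones.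

Step 2
Reactants: 3 1-(2-hydroxy-3,4,5-trimethoxyphenyl)ethan-1-one
Product: 4 2-acetyl-4,4,5,6-tetramethoxycyclohexa-2,5-dien-1-one
Conditions: PhI(OAc)2 (1.05 equiv), MeOH–CH2Cl2 1:4, 0 °C, short reaction time; cold aqueous NaHCO3 wash
Reagents that add atoms: methanol CO
Why: Hypervalent-iodine oxidative dearomatisation of a para-methoxyphenol, in which the trivalent iodine reagent oxidises the phenol by two electrons and methanol is captured at the para carbon that already bears a methoxyl to give the p-quinone dimethyl monoketal, while a short time at 0 °C in a methanol-poor medium limits conjugate addition of methanol.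

Step 3
Reactants: 4 2-acetyl-4,4,5,6-tetramethoxycyclohexa-2,5-dien-1-one
Product: 5 4,4,5,6-tetramethoxy-2-[1-(trimethylsilyloxy)ethenyl]cyclohexa-2,5-dien-1-one
Conditions: LiN(SiMe3)2 (1.1 equiv) added to 4 and Me3SiCl (3 equiv), THF, −78 °C; pentane, filtration, evaporation, used at once
Reagents that add atoms: chlorotrimethylsilane C[Si](C)(C)Cl
Why: Kinetic enolisation with internal silyl quench (enol silane formation), in which the acetyl CH3 holds the only acidic hydrogens of 4, the bulky amide is kept off the β-carbon by the neighbouring quaternary ketal carbon, and the Me3SiCl already present traps the enolate oxygen before the enolate can add to a second dienone.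

Step 4
Reactants: 6 2-hydroxy-6-methoxybenzaldehyde
Product: 7 2-(benzyloxy)-6-methoxybenzaldehyde
Conditions: BnBr, K2CO3, DMF, rt
Reagents that add atoms: benzyl bromide BrCc1ccccc1
Why: Williamson ether synthesis on the only phenol, which masks the acidic OH that would otherwise protonate enol silane 5 or compete as an oxygen nucleophile for the dienone in step 5.

Step 5
Reactants: 5 4,4,5,6-tetramethoxy-2-[1-(trimethylsilyloxy)ethenyl]cyclohexa-2,5-dien-1-one; 7 2-(benzyloxy)-6-methoxybenzaldehyde
Product: 11 (2S)-2-[2-(benzyloxy)-6-methoxyphenyl]-5-hydroxy-6,7,8-trimethoxychroman-4-one, via silyl aldol adduct 8 (not isolated), via free carbinol 9 (not isolated), via cyclised ketal 10 (not isolated)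
Conditions: acyloxyborane (20 mol %) formed in situ from (2S,3S)-2-O-(2,6-diisopropoxybenzoyl)tartaric acid and 3,5-(CF3)2C6H3B(OH)2, EtCN, −78 °C, slow addition of 5 to 7; then Et3N·3HF, −78 to 0 °C
Reagents that add atoms: none
Why: Proposed new method: the boron Lewis acid binds the formyl oxygen of 7 and the CH2 terminus (C3) of the diene C3=C4(OSiMe3)–C4a=C8a of 5 attacks the aldehyde carbon through an open transition state (C2–C3 bond), silyl transfer gives 8 and restores the C4 ketone, and once Et3N·3HF has freed carbinol 9 its oxygen adds to C8a, now the β-carbon of both C4=O and C5=O (O1–C8a bond), to give 10, in which the C8 ketal carbon is the ipso position of a latent arenium ion, so that the mildly acidic medium expels one methoxyl, H8a is lost and ring A aromatises irreversibly with 8-OMe and the chelated 5-OH in place. The closest known reaction types are the chiral-Lewis-acid-catalysed Mukaiyama aldol/cyclisation (formal hetero-Diels–Alder reaction) of 1-methoxy-3-silyloxybutadienes with aromatic aldehydes, the acyloxyborane-catalysed aldol addition of acetophenone-type enol silanes to benzaldehydes, and the Michael addition/methanol-loss aromatisation of quinone monoketals; new is that the diene is embedded in a quinone monoketal, so that the annulation delivers a benzo-fused pyranone. Ring C closes in the 6-endo-trig oxa-Michael mode (C4a=C8a lies inside the new ring), the allowed mode of flavanone closure, here run with the roles of oxygen donor and arene exchanged. C2 is the only lasting stereocentre and is controlled by the catalyst: the acyloxyborane from natural (R,R)-tartaric acid leaves the Re face of bound aromatic aldehydes open, so its enantiomer from (S,S)-tartaric acid should direct 5 to the Si face of 7 and give the S carbinol, which becomes 2S because the C2–O bond is never broken afterwards, while the transient centre C8a vanishes on aromatisation. The step needs attack of the carbinol at C8a and not at C6, C7 or C5, which is secured because C8a is the only hydrogen-bearing, doubly activated ring carbon, C6=C7 is a deactivated dimethoxy-substituted vinylogous ester and hemiketal formation at C5 is reversible and leads nowhere, and it needs ring closure to outrun dehydration to the chalcone-type enone, which the non-basic fluoride source and the irreversible aromatisation should secure. Premature ionisation of the ketal should be slow at −78 °C because before cyclisation the cation is destabilised by the conjugated C5 carbonyl and both positions it would activate (C4a and C6) are substituted.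

Step 6
Reactants: 11 (2S)-2-[2-(benzyloxy)-6-methoxyphenyl]-5-hydroxy-6,7,8-trimethoxychroman-4-one
Product: 12 (2S)-5-hydroxy-2-(2-hydroxy-6-methoxyphenyl)-6,7,8-trimethoxychroman-4-one (target)
Conditions: H2 (1 atm), Pd/C (10 wt %), EtOAc, rt
Reagents that add atoms: none
Why: Catalytic hydrogenolysis of an aryl benzyl ether under neutral conditions, a standard end-game for flavanones in which the O-benzyl bond is cleaved faster than the hindered cyclic C2–O1 bond and no base or acid is present that could open ring C and racemise C2.

**Compound list**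
1 | 1,2,3,4-tetramethoxybenzene | COc1ccc(OC)c(OC)c1OC | starting material
2 | 1-(2,3,4,5-tetramethoxyphenyl)ethan-1-one | CC(=O)c1cc(OC)c(OC)c(OC)c1OC | intermediate
3 | 1-(2-hydroxy-3,4,5-trimethoxyphenyl)ethan-1-one | CC(=O)c1cc(OC)c(OC)c(OC)c1O | intermediate
4 | 2-acetyl-4,4,5,6-tetramethoxycyclohexa-2,5-dien-1-one | CC(=O)C1=CC(OC)(OC)C(OC)=C(OC)C1=O | intermediate
5 | 4,4,5,6-tetramethoxy-2-[1-(trimethylsilyloxy)ethenyl]cyclohexa-2,5-dien-1-one | C=C(O[Si](C)(C)C)C1=CC(OC)(OC)C(OC)=C(OC)C1=O | intermediate
6 | 2-hydroxy-6-methoxybenzaldehyde | COc1cccc(O)c1C=O | starting material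
7 | 2-(benzyloxy)-6-methoxybenzaldehyde | COc1cccc(OCc2ccccc2)c1C=O | intermediate
8 | 2-{(3S)-3-[2-(benzyloxy)-6-methoxyphenyl]-3-(trimethylsilyloxy)propanoyl}-4,4,5,6-tetramethoxycyclohexa-2,5-dien-1-one | COc1cccc(OCc2ccccc2)c1[C@@H](O[Si](C)(C)C)CC(=O)C1=CC(OC)(OC)C(OC)=C(OC)C1=O | intermediate
9 | 2-{(3S)-3-[2-(benzyloxy)-6-methoxyphenyl]-3-hydroxypropanoyl}-4,4,5,6-tetramethoxycyclohexa-2,5-dien-1-one | COc1cccc(OCc2ccccc2)c1[C@@H](O)CC(=O)C1=CC(OC)(OC)C(OC)=C(OC)C1=O | intermediate
10 | (2S)-2-[2-(benzyloxy)-6-methoxyphenyl]-5-hydroxy-6,7,8,8-tetramethoxy-2,3,8,8a-tetrahydro-4H-chromen-4-one (enol form; either C8a epimer, both converge) | COc1cccc(OCc2ccccc2)c1[C@@H]1CC(=O)C2=C(O)C(OC)=C(OC)C(OC)(OC)C2O1 | intermediate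
11 | (2S)-2-[2-(benzyloxy)-6-methoxyphenyl]-5-hydroxy-6,7,8-trimethoxychroman-4-one | COc1cccc(OCc2ccccc2)c1[C@@H]1CC(=O)c2c(O)c(OC)c(OC)c(OC)c2O1 | intermediate
12 | (2S)-5-hydroxy-2-(2-hydroxy-6-methoxyphenyl)-6,7,8-trimethoxychroman-4-one | COc1cccc(O)c1[C@@H]1CC(=O)c2c(O)c(OC)c(OC)c(OC)c2O1 | target

Total step count: 6. Longest linear sequence: 5 (steps 1, 2, 3, 5, 6).

**Steps most likely to fail**

1. Step 5.
   - What may go wrong:
     - slow addition of the attenuated enol silane to the hindered, electron-rich aldehyde;
     - poor facial selectivity;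
     - Lewis-acid ionisation of the ketal;
     - intermolecular Mukaiyama–Michael addition of 5 to the acyl dienone of the first-formed adduct.
   - The fallback sets out from 3 and 7 and comes back at 9. It makes the two bonds in separate operations that each have precedent.
   - Ketone 3 is silylated on both oxygens (Me3SiOTf, Et3N, CH2Cl2, 0 °C; no Michael acceptor is present at this stage). This gives 1-[3,4,5-trimethoxy-2-(trimethylsilyloxy)phenyl]-1-(trimethylsilyloxy)ethene F1, an ordinary acetophenone-type enol silane within the known scope of the acyloxyborane-catalysed Mukaiyama aldol addition.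
   - With 7 and the same catalyst, F1 should give the doubly silylated (S)-aldol F2.
   - Et3N·3HF frees (3S)-3-[2-(benzyloxy)-6-methoxyphenyl]-3-hydroxy-1-(2-hydroxy-3,4,5-trimethoxyphenyl)propan-1-one F3.
   - PhI(OAc)2 in MeOH–CH2Cl2 at 0 °C then raises ring A of F3 to the monoketal level. The product is 9, which closes and aromatises to 11 as in the route.

2. Step 3.
   - What may go wrong: the dienone enolate adds to the Michael acceptor of a second molecule, or the amide base adds, before silylation.
   - The fallback sets out from 4 and 7 and comes back at 11. It gives up both the isolated enol silane and catalyst control.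
   - Enolisation with (c-C6H11)2BCl and Et3N in Et2O at −78 °C is a Lewis-acid-assisted deprotonation that passes through no free enolate. It gives the enol dicyclohexylborinate F4, which is inert to Michael acceptors but adds to 7 through a closed six-membered transition state.
   - The addition gives the racemic boron aldolate F5.
   - Non-oxidative cleavage (MeOH, pH 7 buffer) gives the racemic carbinol F6.
   - Dilute AcOH in CH2Cl2 closes F6 through the racemic cyclised ketal F7 to the racemic benzyl-protected flavanone F8.
   - Preparative HPLC on a chiral phase separates 11 from its (2R) enantiomer F9.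

3. Step 2.
   - What may go wrong: methanol adds in conjugate fashion to the doubly activated β-carbon of 4, followed by re-aromatisation and further oxidation.
   - The fallback sets out from 3 and comes back at 4. It unveils the second activating carbonyl only in an aprotic medium.
   - NaBH4 in MeOH reduces 3 to racemic 6-(1-hydroxyethyl)-2,3,4-trimethoxyphenol F10.
   - PhI(OAc)2/MeOH converts F10 into the much less electrophilic racemic 2-(1-hydroxyethyl)-4,4,5,6-tetramethoxycyclohexa-2,5-dien-1-one F11.
   - Dess–Martin periodinane with NaHCO3 in CH2Cl2 oxidises the allylic carbinol of F11 to 4.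

**Further compounds**
F1 | step 5 | 1-[3,4,5-trimethoxy-2-(trimethylsilyloxy)phenyl]-1-(trimethylsilyloxy)ethene | C=C(O[Si](C)(C)C)c1cc(OC)c(OC)c(OC)c1O[Si](C)(C)C
F2 | step 5 | (3S)-3-[2-(benzyloxy)-6-methoxyphenyl]-1-[3,4,5-trimethoxy-2-(trimethylsilyloxy)phenyl]-3-(trimethylsilyloxy)propan-1-one | COc1cccc(OCc2ccccc2)c1[C@@H](O[Si](C)(C)C)CC(=O)c1cc(OC)c(OC)c(OC)c1O[Si](C)(C)C
F3 | step 5 | (3S)-3-[2-(benzyloxy)-6-methoxyphenyl]-3-hydroxy-1-(2-hydroxy-3,4,5-trimethoxyphenyl)propan-1-one | COc1cccc(OCc2ccccc2)c1[C@@H](O)CC(=O)c1cc(OC)c(OC)c(OC)c1O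
F4 | step 3 | 2-[1-(dicyclohexylboranyloxy)ethenyl]-4,4,5,6-tetramethoxycyclohexa-2,5-dien-1-one | C=C(OB(C1CCCCC1)C1CCCCC1)C1=CC(OC)(OC)C(OC)=C(OC)C1=O
F5 | step 3 | racemic dicyclohexylboron aldolate of 4 and 7 | COc1cccc(OCc2ccccc2)c1C(CC(=O)C1=CC(OC)(OC)C(OC)=C(OC)C1=O)OB(C1CCCCC1)C1CCCCC1
F6 | step 3 | racemic 2-{3-[2-(benzyloxy)-6-methoxyphenyl]-3-hydroxypropanoyl}-4,4,5,6-tetramethoxycyclohexa-2,5-dien-1-one | COc1cccc(OCc2ccccc2)c1C(O)CC(=O)C1=CC(OC)(OC)C(OC)=C(OC)C1=O
F7 | step 3 | racemic 2-[2-(benzyloxy)-6-methoxyphenyl]-5-hydroxy-6,7,8,8-tetramethoxy-2,3,8,8a-tetrahydro-4H-chromen-4-one | COc1cccc(OCc2ccccc2)c1C1CC(=O)C2=C(O)C(OC)=C(OC)C(OC)(OC)C2O1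
F8 | step 3 | racemic 2-[2-(benzyloxy)-6-methoxyphenyl]-5-hydroxy-6,7,8-trimethoxychroman-4-one | COc1cccc(OCc2ccccc2)c1C1CC(=O)c2c(O)c(OC)c(OC)c(OC)c2O1
F9 | step 3 | (2R)-2-[2-(benzyloxy)-6-methoxyphenyl]-5-hydroxy-6,7,8-trimethoxychroman-4-one | COc1cccc(OCc2ccccc2)c1[C@H]1CC(=O)c2c(O)c(OC)c(OC)c(OC)c2O1
F10 | step 2 | racemic 6-(1-hydroxyethyl)-2,3,4-trimethoxyphenol | CC(O)c1cc(OC)c(OC)c(OC)c1O
F11 | step 2 | racemic 2-(1-hydroxyethyl)-4,4,5,6-tetramethoxycyclohexa-2,5-dien-1-one | CC(O)C1=CC(OC)(OC)C(OC)=C(OC)C1=O
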